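## Retrosynthetic overview

- The target is the bis-deprotected form of a protected 12-membered macrocycle. That macrocycle comes from an open-chain seco ester by closing the ring at the diaryl ether C–O bond: an intramolecular Ullmann-type coupling of the ring B phenoxide with a ring A aryl iodide, far from the lactone and from both stereocentres.
- Enabling feature: ring B carries its ether oxygen (on C1') ortho to the Z-alkenyl arm (C6'). Ring A carries the ester carbon (C1) and the ether carbon (C5, para to the C2 methyl, flanked by two hydrogens) in a 1,3 relation. The Z-olefin and the two arenes therefore fold the chain so that the C1' phenoxide reaches an unhindered C5–I, and the other ring B oxygens (C4'–OH and C5'–CH2OH) can be tied into a temporary benzodioxine ring.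
- The seco ester comes from acylation of a Z-allylic alcohol fragment with 5-iodo-2-methylbenzoic acid. The Z-olefin comes from an alkyne (Lindlar), and the (S,S)-threo diol pattern from chelation-controlled addition of a ring B aryl alkyne to an (S)-α-alkoxy aldehyde made from (S)-oct-1-en-3-ol.
- The ring B alkyne comes from 2-bromo-1,4-dimethoxybenzene by ortho-lithiation/formylation, demethylation, reduction, ketalisation, silylation and Sonogashira coupling.
- Ring order: rings A and B are bought as arenes; the temporary benzodioxine ring is formed in step 4; the 12-membered lactone ring is closed in step 15 and the benzodioxine is opened in step 16.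

Key step: step 15

Remarks on the chemistry: the target is read as the (S,S)-threo diol monoester with a Z-olefin. (S)-Oct-1-en-3-ol is assumed to be a purchasable, enantiopure material. Abbreviations: PMB = 4-methoxybenzyl, TBS = tert-butyldimethylsilyl, TIPS = tri(propan-2-yl)silyl.

## Route

Step 1
Reactants: 1 2-bromo-1,4-dimethoxybenzene
Product: 3 2-bromo-3,6-dimethoxybenzaldehyde, via aryllithium 2 (not isolated)
Conditions: LiN(iPr)2, THF, –78 °C; DMF, –78 → 0 °C; aq. HCl
Reagents that add atoms: N,N-dimethylformamide, CN(C)C=O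
Why: Directed ortho-metalation followed by formylation: the C–H between bromine and methoxy is the most acidic ring position, LiN(iPr)2 deprotonates it at –78 °C without bromine–lithium exchange or aryne formation, and DMF traps the aryllithium as the aldehyde.

Step 2
Reactants: 3 2-bromo-3,6-dimethoxybenzaldehyde
Product: 4 2-bromo-3,6-dihydroxybenzaldehyde
Conditions: BBr3, CH2Cl2, –78 °C → rt; H2O
Reagents that add atoms: none
Why: BBr3 ether cleavage (O–B coordination, bromide attack at methyl) removes both methyl groups, and the aldehyde is returned on hydrolysis.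

Step 3
Reactants: 4 2-bromo-3,6-dihydroxybenzaldehyde
Product: 5 2-bromo-3-(hydroxymethyl)benzene-1,4-diol
Conditions: NaBH4, MeOH (degassed), 0 °C, under argon
Reagents that add atoms: none
Why: NaBH4 reduction of the aldehyde gives the salicyl-type benzylic alcohol; the inert atmosphere keeps the hydroquinone from air oxidation to the quinone.

Step 4
Reactants: 5 2-bromo-3-(hydroxymethyl)benzene-1,4-diol
Product: 6 5-bromo-2,2-dimethyl-4H-1,3-benzodioxin-6-ol
Conditions: 2,2-dimethoxypropane, TsOH·H2O (cat.), acetone, rt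
Reagents that add atoms: 2,2-dimethoxypropane, COC(C)(C)OC
Why: Acid-catalysed transketalisation (isopropylidene ketal formation): only the C4' phenol and the adjacent CH2OH can close a six-membered 1,3-dioxine, so the phenol next to bromine (the future C1' ether oxygen) stays free.

Step 5
Reactants: 6 5-bromo-2,2-dimethyl-4H-1,3-benzodioxin-6-ol
Product: 7 [(5-bromo-2,2-dimethyl-4H-1,3-benzodioxin-6-yl)oxy]tri(propan-2-yl)silane
Conditions: TIPSCl, imidazole, DMF, rt
Reagents that add atoms: chlorotri(propan-2-yl)silane, CC(C)[Si](Cl)(C(C)C)C(C)C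
Why: Silyl ether formation at the one free phenol; an aryl TIPS ether should withstand n-BuLi at low temperature, K2CO3/MeOH and DDQ, yet be cleaved by fluoride far faster than an alkyl TBS ether, which is what step 14 needs.

Step 6
Reactants: 7 [(5-bromo-2,2-dimethyl-4H-1,3-benzodioxin-6-yl)oxy]tri(propan-2-yl)silane
Product: 9 [(5-ethynyl-2,2-dimethyl-4H-1,3-benzodioxin-6-yl)oxy]tri(propan-2-yl)silane, via TMS-alkyne 8 (not isolated)
Conditions: Pd(PhCN)2Cl2 (cat.), P(t-Bu)3·HBF4 (cat.), CuI (cat.), HC≡CSiMe3, HN(iPr)2, 1,4-dioxane, rt → 50 °C; then K2CO3, MeOH, rt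
Reagents that add atoms: ethynyltrimethylsilane, C#C[Si](C)(C)C
Why: Sonogashira coupling, in which the bulky electron-rich phosphine lets zerovalent palladium insert into the hindered electron-rich C–Br bond, followed by methanolysis of the alkynyl C–Si bond; the phenol must be capped here because a free ortho-alkynylphenol would cyclise to a benzofuran.

Step 7
Reactants: 10 (S)-oct-1-en-3-ol
Product: 11 (3S)-3-(4-methoxybenzyloxy)oct-1-ene
Conditions: NaH, PMBCl, Bu4NI (cat.), THF/DMF, 0 °C → rt
Reagents that add atoms: 4-methoxybenzyl chloride, COc1ccc(CCl)cc1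
Why: Williamson etherification of the alkoxide leaves the stereocentre untouched and installs an ether oxygen that can chelate in step 9 and be removed oxidatively in step 11.

Step 8
Reactants: 11 (3S)-3-(4-methoxybenzyloxy)oct-1-ene
Product: 13 (2S)-2-(4-methoxybenzyloxy)heptanal, via ozonide 12 (not isolated)
Conditions: O3, CH2Cl2, –78 °C (Sudan red 7B as end-point indicator); PPh3, –78 °C → rt
Reagents that add atoms: ozone, [O-][O+]=O
Why: Ozonolysis (Criegee mechanism) with PPh3 reduction of the ozonide excises the terminal CH2 and gives the α-alkoxy aldehyde, which is used crude and cold so that the α-stereocentre does not epimerise.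

Step 9
Reactants: 9 [(5-ethynyl-2,2-dimethyl-4H-1,3-benzodioxin-6-yl)oxy]tri(propan-2-yl)silane; 13 (2S)-2-(4-methoxybenzyloxy)heptanal
Product: 16 (3S,4S)-4-(4-methoxybenzyloxy)-1-[2,2-dimethyl-6-(TIPS-oxy)-4H-1,3-benzodioxin-5-yl]non-1-yn-3-ol, via lithium acetylide 14 (not isolated), via alkynylzinc bromide 15 (not isolated)
Conditions: 9, n-BuLi, Et2O, –78 °C; ZnBr2, 0 °C; 13, –78 → 0 °C; aq. NH4Cl
Reagents that add atoms: none
Why: Chelation-controlled (Cram chelate) addition of an alkynylzinc halide to an α-alkoxy aldehyde: divalent zinc bridges the carbonyl and PMB-ether oxygens in a five-membered ring and the acetylide adds to the face anti to the pentyl group, which should set the new (3S) carbinol syn (threo) to the existing (4S) centre.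

Step 10
Reactants: 16 (3S,4S)-4-(4-methoxybenzyloxy)-1-[2,2-dimethyl-6-(TIPS-oxy)-4H-1,3-benzodioxin-5-yl]non-1-yn-3-ol
Product: 17 (3S,4S)-3-(TBS-oxy)-4-(4-methoxybenzyloxy)-1-[2,2-dimethyl-6-(TIPS-oxy)-4H-1,3-benzodioxin-5-yl]non-1-yne
Conditions: TBSOTf, 2,6-lutidine, CH2Cl2, –78 → 0 °C
Reagents that add atoms: tert-butyldimethylsilyl trifluoromethanesulfonate, CC(C)(C)[Si](C)(C)OS(=O)(=O)C(F)(F)F
Why: Silylation of the propargylic alcohol with the silyl triflate and a hindered pyridine base; the TBS ether blocks this oxygen against acylation in step 13 and against acyl migration under the carbonate of step 15.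

Step 11
Reactants: 17 (3S,4S)-3-(TBS-oxy)-4-(4-methoxybenzyloxy)-1-[2,2-dimethyl-6-(TIPS-oxy)-4H-1,3-benzodioxin-5-yl]non-1-yne
Product: 18 (3S,4S)-3-(TBS-oxy)-1-[2,2-dimethyl-6-(TIPS-oxy)-4H-1,3-benzodioxin-5-yl]non-1-yn-4-ol
Conditions: DDQ, CH2Cl2/pH 7 phosphate buffer, 0 °C
Reagents that add atoms: none
Why: Oxidative PMB cleavage by DDQ (hydride abstraction to the oxocarbenium ion, then hydrolysis) frees the C4 hydroxyl; the buffered two-phase medium protects the ketal and the silyl ethers, and the step is run on the alkyne because it is less oxidisable than the later styrene.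

Step 12
Reactants: 18 (3S,4S)-3-(TBS-oxy)-1-[2,2-dimethyl-6-(TIPS-oxy)-4H-1,3-benzodioxin-5-yl]non-1-yn-4-ol
Product: 19 (1Z,3S,4S)-3-(TBS-oxy)-1-[2,2-dimethyl-6-(TIPS-oxy)-4H-1,3-benzodioxin-5-yl]non-1-en-4-ol
Conditions: H2 (1 atm), Pd/CaCO3 poisoned with Pb(OAc)2 (Lindlar catalyst), quinoline, EtOAc, rt
Reagents that add atoms: none
Why: Lindlar semi-hydrogenation delivers both hydrogens to one face of the alkyne on the poisoned palladium surface and so should give the Z-olefin; it is placed before the aryl iodide enters the molecule to exclude hydrodehalogenation.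

Step 13
Reactants: 19 (1Z,3S,4S)-3-(TBS-oxy)-1-[2,2-dimethyl-6-(TIPS-oxy)-4H-1,3-benzodioxin-5-yl]non-1-en-4-ol; 20 5-iodo-2-methylbenzoic acid
Product: 22 (1Z,3S,4S)-3-(TBS-oxy)-1-[2,2-dimethyl-6-(TIPS-oxy)-4H-1,3-benzodioxin-5-yl]non-1-en-4-yl 5-iodo-2-methylbenzoate, via acid chloride 21 (not isolated)
Conditions: 20, (COCl)2, DMF (cat.), CH2Cl2, rt, evaporate; then 19, Et3N, DMAP, CH2Cl2, 0 °C → rt
Reagents that add atoms: none
Why: Acylation of the secondary alcohol by the acid chloride under DMAP nucleophilic catalysis, chosen because both partners are hindered; the C4–O bond is not broken, so the (4S) configuration is retained.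

Step 14
Reactants: 22 (1Z,3S,4S)-3-(TBS-oxy)-1-[2,2-dimethyl-6-(TIPS-oxy)-4H-1,3-benzodioxin-5-yl]non-1-en-4-yl 5-iodo-2-methylbenzoate
Product: 23 (1Z,3S,4S)-3-(TBS-oxy)-1-(6-hydroxy-2,2-dimethyl-4H-1,3-benzodioxin-5-yl)non-1-en-4-yl 5-iodo-2-methylbenzoate
Conditions: Bu4NF, AcOH, THF, 0 °C
Reagents that add atoms: none
Why: Fluoride-mediated desilylation, selective for the aryl silyl ether because phenoxide is the better leaving group at silicon; AcOH buffering and 0 °C should keep the secondary TBS ether and the ester in place.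

Step 15
Reactants: 23 (1Z,3S,4S)-3-(TBS-oxy)-1-(6-hydroxy-2,2-dimethyl-4H-1,3-benzodioxin-5-yl)non-1-en-4-yl 5-iodo-2-methylbenzoate
Product: 24 protected macrocycle (the 12-membered diaryl ether lactone of the target carrying the allylic oxygen as TBS ether and the C4'–O/C5'–CH2O pair as isopropylidene ketal)
Conditions: CuI, N,N-dimethylglycine hydrochloride, Cs2CO3, 1,4-dioxane, 90 °C, syringe-pump addition of 23 to a final 2 mM
Reagents that add atoms: none
Why: Cs2CO3 deprotonates the only free hydroxyl, the C1' phenol of ring B, and the phenoxide binds CuI carrying the dimethylglycinate ligand; this monovalent copper phenoxide adds oxidatively into the C5–I bond of ring A held in the same molecule, and reductive elimination from the trivalent copper aryl phenoxide forms the C5–O bond. The closest known reaction type is the amino-acid-ligated Ullmann diaryl ether coupling in its intramolecular form, which is established for closing macrocyclic diaryl ethers. The 12-membered ring is closed by macro-etherification at an sp2 carbon with the metal templating both chain ends; no new stereocentre is formed, and the two (S) centres and the Z-olefin are spectators because the allylic oxygen is silylated, so neither acyl migration nor elimination is open under carbonate. The step needs intramolecular to beat intermolecular coupling, which slow addition to high dilution and the built-in turn (Z-olefin ortho to the phenoxide, 1,3-placed ester and iodide on ring A) should secure. It also needs reaction at one oxygen only, which is secured because the C4' and benzylic oxygens are locked in the benzodioxine ring. The iodide carbon is para to the methyl group and has two ortho hydrogens, so the electrophilic site is unhindered and the hindered partner is the nucleophile, the arrangement this copper system tolerates best.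

Step 16
Reactants: 24 protected macrocycle
Product: 25 target macrolide CNP0191798.1
Conditions: aq. HF (48%), MeCN, 0 °C → rt (plastic vessel)
Reagents that add atoms: none
Why: Acidic fluoride should cleave the secondary TBS ether and hydrolyse the phenol-derived isopropylidene ketal in one operation; the weakly acidic, non-nucleophilic medium is chosen to spare the lactone, the Z-styrene and the allylic alcohol.

## Compound list

1 | 2-bromo-1,4-dimethoxybenzene | COc1ccc(OC)c(Br)c1 | starting material
2 | (2-bromo-3,6-dimethoxyphenyl)lithium | COc1ccc(OC)c(Br)c1[Li] | intermediate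
3 | 2-bromo-3,6-dimethoxybenzaldehyde | COc1ccc(OC)c(Br)c1C=O | intermediate
4 | 2-bromo-3,6-dihydroxybenzaldehyde | Oc1ccc(O)c(Br)c1C=O | intermediate
5 | 2-bromo-3-(hydroxymethyl)benzene-1,4-diol | Oc1ccc(O)c(Br)c1CO | intermediate
6 | 5-bromo-2,2-dimethyl-4H-1,3-benzodioxin-6-ol | CC1(C)OCc2c(Br)c(O)ccc2O1 | intermediate
7 | [(5-bromo-2,2-dimethyl-4H-1,3-benzodioxin-6-yl)oxy]tri(propan-2-yl)silane | CC(C)[Si](Oc1ccc2OC(C)(C)OCc2c1Br)(C(C)C)C(C)C | intermediate
8 | trimethyl({2,2-dimethyl-6-[tri(propan-2-yl)silyloxy]-4H-1,3-benzodioxin-5-yl}ethynyl)silane | CC(C)[Si](Oc1ccc2OC(C)(C)OCc2c1C#C[Si](C)(C)C)(C(C)C)C(C)C | intermediate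
9 | [(5-ethynyl-2,2-dimethyl-4H-1,3-benzodioxin-6-yl)oxy]tri(propan-2-yl)silane | CC(C)[Si](Oc1ccc2OC(C)(C)OCc2c1C#C)(C(C)C)C(C)C | intermediate
10 | (S)-oct-1-en-3-ol | CCCCC[C@H](O)C=C | starting material
11 | (3S)-3-(4-methoxybenzyloxy)oct-1-ene | CCCCC[C@H](OCc1ccc(OC)cc1)C=C | intermediate
12 | 3-[(1S)-1-(4-methoxybenzyloxy)hexyl]-1,2,4-trioxolane (ozonide, ring carbon unassigned) | CCCCC[C@H](OCc1ccc(OC)cc1)C1OCOO1 | intermediate
13 | (2S)-2-(4-methoxybenzyloxy)heptanal | CCCCC[C@H](OCc1ccc(OC)cc1)C=O | intermediate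
14 | lithium acetylide of 9 | CC(C)[Si](Oc1ccc2OC(C)(C)OCc2c1C#C[Li])(C(C)C)C(C)C | intermediate
15 | alkynylzinc bromide of 9 | CC(C)[Si](Oc1ccc2OC(C)(C)OCc2c1C#C[Zn]Br)(C(C)C)C(C)C | intermediate
16 | (3S,4S)-4-(4-methoxybenzyloxy)-1-{2,2-dimethyl-6-[tri(propan-2-yl)silyloxy]-4H-1,3-benzodioxin-5-yl}non-1-yn-3-ol | CCCCC[C@H](OCc1ccc(OC)cc1)[C@@H](O)C#Cc1c(O[Si](C(C)C)(C(C)C)C(C)C)ccc2OC(C)(C)OCc12 | intermediate
17 | 3-O-TBS ether of 16, (3S,4S) | CCCCC[C@H](OCc1ccc(OC)cc1)[C@@H](O[Si](C)(C)C(C)(C)C)C#Cc1c(O[Si](C(C)C)(C(C)C)C(C)C)ccc2OC(C)(C)OCc12 | intermediate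
18 | (3S,4S)-3-(tert-butyldimethylsilyloxy)-1-{2,2-dimethyl-6-[tri(propan-2-yl)silyloxy]-4H-1,3-benzodioxin-5-yl}non-1-yn-4-ol | CCCCC[C@H](O)[C@@H](O[Si](C)(C)C(C)(C)C)C#Cc1c(O[Si](C(C)C)(C(C)C)C(C)C)ccc2OC(C)(C)OCc12 | intermediate
19 | (1Z,3S,4S)-3-(tert-butyldimethylsilyloxy)-1-{2,2-dimethyl-6-[tri(propan-2-yl)silyloxy]-4H-1,3-benzodioxin-5-yl}non-1-en-4-ol | CCCCC[C@H](O)[C@@H](O[Si](C)(C)C(C)(C)C)/C=C\c1c(O[Si](C(C)C)(C(C)C)C(C)C)ccc2OC(C)(C)OCc12 | intermediate
20 | 5-iodo-2-methylbenzoic acid | Cc1ccc(I)cc1C(=O)O | starting material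
21 | 5-iodo-2-methylbenzoyl chloride | Cc1ccc(I)cc1C(=O)Cl | intermediate
22 | (1Z,3S,4S)-3-(tert-butyldimethylsilyloxy)-1-{2,2-dimethyl-6-[tri(propan-2-yl)silyloxy]-4H-1,3-benzodioxin-5-yl}non-1-en-4-yl 5-iodo-2-methylbenzoate | CCCCC[C@H](OC(=O)c1cc(I)ccc1C)[C@@H](O[Si](C)(C)C(C)(C)C)/C=C\c1c(O[Si](C(C)C)(C(C)C)C(C)C)ccc2OC(C)(C)OCc12 | intermediate
23 | (1Z,3S,4S)-3-(tert-butyldimethylsilyloxy)-1-(6-hydroxy-2,2-dimethyl-4H-1,3-benzodioxin-5-yl)non-1-en-4-yl 5-iodo-2-methylbenzoate | CCCCC[C@H](OC(=O)c1cc(I)ccc1C)[C@@H](O[Si](C)(C)C(C)(C)C)/C=C\c1c(O)ccc2OC(C)(C)OCc12 | intermediate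
24 | protected macrocycle: (S,S,Z)-12-membered diaryl ether lactone, allylic O-TBS, ring B as 2,2-dimethyl-1,3-benzodioxine | CCCCC[C@@H]1OC(=O)c2cc(ccc2C)Oc2ccc3OC(C)(C)OCc3c2/C=C\[C@@H]1O[Si](C)(C)C(C)(C)C | intermediate
25 | CNP0191798.1: (S,S,Z)-12-membered diaryl ether lactone with pentyl on the lactone carbinol carbon, free allylic OH, ring A methyl, ring B phenol and CH2OH | CCCCC[C@@H]1OC(=O)c2cc(ccc2C)Oc2ccc(O)c(CO)c2/C=C\[C@@H]1O | target

## Count and risks

Total step count: 16. Longest linear sequence: 14 steps (steps 1–6, then 9–16).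

Steps most likely to fail:

1. Step 15. At 90 °C, oligomerisation and hydrodeiodination may outrun closure of the 12-membered ring, or reductive elimination may be slow in the strained transition state. The fallback closes the same bond oxidatively at room temperature and sets out from 19. Acylation of 19 with commercial 2-methyl-5-(4,4,5,5-tetramethyl-1,3,2-dioxaborolan-2-yl)benzoic acid (EDC·HCl, DMAP, CH2Cl2) would give the aryl boronate ester F1. Bu4NF/AcOH in THF at 0 °C would free the phenol to give the phenol boronate F2. Chan–Lam coupling (Cu(OAc)2, pyridine, 4 Å molecular sieves, air, CH2Cl2, rt, high dilution) would then proceed by boron-to-copper transmetalation at divalent copper, oxidation to trivalent copper and C–O reductive elimination, returning to the route at 24.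

2. Step 9. Facial selectivity may be poor if the zinc chelate is loose and open-chain (Felkin-type) addition competes. The fallback replaces substrate control by reagent control and sets out from 16 obtained as a mixture of C3 epimers. Dess–Martin periodinane (CH2Cl2, NaHCO3) would converge both epimers to the ynone F3. Noyori asymmetric transfer hydrogenation with RuCl[(R,R)-TsDPEN](p-cymene) in iPrOH would then reduce it. With the alkynyl group taking the place of the aryl group in the usual model, the (R,R) ligand is the enantiomer expected to give the (3S) carbinol, returning to the route at 16 as a single diastereomer.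

3. Step 12. The hindered, electron-rich internal alkyne may stall, over-reduce, or isomerise on the catalyst. The fallback fixes the Z geometry before fragment union and sets out from 9. Iodination (N-iodosuccinimide, AgNO3 cat., acetone) would give the iodoalkyne F4. Diimide reduction (2-nitrobenzenesulfonyl hydrazide, Et3N) would give the (Z)-iodoalkene F5 by syn hydrogen delivery. Iodine–lithium exchange with retention (t-BuLi, Et2O, –78 °C), transmetalation with MgBr2·OEt2 and chelation-controlled addition to aldehyde 13 would give the Z-allylic alcohol F6. Silylation (TBSOTf, 2,6-lutidine) would give the bis-silyl PMB ether F7, and DDQ cleavage of the PMB ether returns to the route at 19.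

## Further compounds

F1 | step 15 | aryl boronate ester: 19 acylated on O4 by 2-methyl-5-(4,4,5,5-tetramethyl-1,3,2-dioxaborolan-2-yl)benzoic acid, (1Z,3S,4S) | CCCCC[C@H](OC(=O)c1cc(B2OC(C)(C)C(C)(C)O2)ccc1C)[C@@H](O[Si](C)(C)C(C)(C)C)/C=C\c1c(O[Si](C(C)C)(C(C)C)C(C)C)ccc2OC(C)(C)OCc12
F2 | step 15 | phenol boronate: F1 without the TIPS group, (1Z,3S,4S) | CCCCC[C@H](OC(=O)c1cc(B2OC(C)(C)C(C)(C)O2)ccc1C)[C@@H](O[Si](C)(C)C(C)(C)C)/C=C\c1c(O)ccc2OC(C)(C)OCc12
F3 | step 9 | ynone: (4S)-4-(4-methoxybenzyloxy)-1-{2,2-dimethyl-6-[tri(propan-2-yl)silyloxy]-4H-1,3-benzodioxin-5-yl}non-1-yn-3-one | CCCCC[C@H](OCc1ccc(OC)cc1)C(=O)C#Cc1c(O[Si](C(C)C)(C(C)C)C(C)C)ccc2OC(C)(C)OCc12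
F4 | step 12 | iodoalkyne: {[5-(iodoethynyl)-2,2-dimethyl-4H-1,3-benzodioxin-6-yl]oxy}tri(propan-2-yl)silane | CC(C)[Si](Oc1ccc2OC(C)(C)OCc2c1C#CI)(C(C)C)C(C)C
F5 | step 12 | (Z)-iodoalkene: ({5-[(Z)-2-iodoethenyl]-2,2-dimethyl-4H-1,3-benzodioxin-6-yl}oxy)tri(propan-2-yl)silane | CC(C)[Si](Oc1ccc2OC(C)(C)OCc2c1/C=C\I)(C(C)C)C(C)C
F6 | step 12 | Z-allylic alcohol: (1Z,3S,4S)-4-(4-methoxybenzyloxy)-1-{2,2-dimethyl-6-[tri(propan-2-yl)silyloxy]-4H-1,3-benzodioxin-5-yl}non-1-en-3-ol | CCCCC[C@H](OCc1ccc(OC)cc1)[C@@H](O)/C=C\c1c(O[Si](C(C)C)(C(C)C)C(C)C)ccc2OC(C)(C)OCc12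
F7 | step 12 | bis-silyl PMB ether: 3-O-TBS ether of F6, (1Z,3S,4S) | CCCCC[C@H](OCc1ccc(OC)cc1)[C@@H](O[Si](C)(C)C(C)(C)C)/C=C\c1c(O[Si](C(C)C)(C(C)C)C(C)C)ccc2OC(C)(C)OCc12
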